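**Retrosynthetic overview**
- The hydrogen sulfate and the free hydroquinone come last, from a secondary alcohol whose C–O bond is made by oxidising a C–B bond.
- Key step: the C2–C3 bond and the C2 stereocentre are made together by a lithiation–borylation union (stereospecific 1,2-metallate rearrangement) of an α-lithiated decalinylethyl triisopropylbenzoate (fragment A) with a secondary alkyl boronic ester (fragment B); no aldehyde, aldol or crotylation is used.
- Fragment A belongs to the enantiomeric drimane series, which sclareolide cannot supply, so it is made by an enantioselective proton-initiated bicyclisation of homofarnesyl triisopropylbenzoate: ring A first (chiral acid), ring B second (superacid); the ester carried through is the later lithiation handle.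
- Fragment B: 5-chloropent-1-yne is carboaluminated and cross-coupled with a benzylic chloride (E-alkene and arene in one step), borylated, and homologated with lithiated ethyl triisopropylbenzoate to set the methyl stereocentre.
- Ring order: arene bought in, then ring A, then ring B.

Assumption: the target is taken exactly as drawn, i.e. the free hydrogen sulfate with a (1R,4aR,8aR)-decalin, 2S,3S side-chain centres and a 7E alkene, so the last step ends with exchange of the counter-ion for a proton.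

Short forms used in the step lines (full names are in the compound list): TIB ester = 2,4,6-tri(propan-2-yl)benzoate; TIPS = tri(propan-2-yl)silyl; Bpin = 4,4,5,5-tetramethyl-1,3,2-dioxaborolan-2-yl; Dec = (1R,4aR,8aR)-2,5,5,8a-tetramethyl-1,4,4a,5,6,7,8,8a-octahydronaphthalen-1-yl; ArSi = 2,5-bis(TIPS-oxy)phenyl.

**Route**

Step 1
Reactants: 1 2,4,6-tri(propan-2-yl)benzoic acid
Product: 2 methyl TIB ester
Conditions: MeI, K2CO3, DMF, rt
Reagents that add atoms: iodomethane, CI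
Why: SN2 O-alkylation of the carboxylate (esterification) works because the carboxylate oxygen is accessible even though the carbonyl carbon is shielded; no stereocentre is formed.

Step 2
Reactants: 2 methyl TIB ester; 3 (2E,6E)-1-bromo-3,7,11-trimethyldodeca-2,6,10-triene (farnesyl bromide)
Product: 5 (3E,7E)-4,8,12-trimethyltrideca-3,7,11-trien-1-yl TIB ester (homofarnesyl TIB ester), via lithiomethyl TIB ester 4 (not isolated)
Conditions: s-BuLi, TMEDA, THF, −78 °C; then 3, −78 °C → 0 °C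
Reagents that add atoms: none
Why: Dipole-stabilised α-lithiation of the hindered methyl ester (Beak-type hydroxymethyl-anion equivalent) followed by SN2 alkylation at the primary allylic bromide adds one carbon and installs the ester handle while leaving both E alkenes untouched; no stereocentre is formed.

Step 3
Reactants: 5 homofarnesyl TIB ester
Product: 7 2-Dec-ethyl TIB ester (fragment A), via monocyclic ester 6 (not isolated)
Conditions: (S)-2'-[(2-fluorophenyl)methoxy]-1,1'-binaphthalen-2-ol·SnCl4 (1.1 equiv), toluene, −78 °C, 48 h; pyridine quench, short SiO2 filtration; then FSO3H (5 equiv), i-PrNO2, −78 °C, 20 min; Et3N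
Reagents that add atoms: none
Why: Proposed new method: a two-stage cation–olefin bicyclisation in which the chiral Lewis-acid-assisted Brønsted acid protonates the terminal alkene face-selectively and closes ring A (fixing C4a as R; the S acid is chosen as the antipode of the one that gives the natural series in homofarnesyl ether cyclisations), after which the superacid re-protonates the monocyclic alkene to the tertiary cation that closes ring B through a chair transition state on the E alkene (trans fusion and equatorial side chain, so 8aR and 1R follow from 4aR) and loses the axial C3 proton to give the 2,3-alkene; the closest known reactions are chiral-acid-induced enantioselective cyclisations of homofarnesyl ethers completed with an achiral acid and fluorosulfonic acid cyclisations of farnesyl esters that end in the same trisubstituted ring alkene, the hindered protonated benzoate acting as a non-participating terminus.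

Step 4
Reactants: 8 2,5-dihydroxybenzaldehyde
Product: 9 2,5-bis(TIPS-oxy)benzaldehyde
Conditions: i-Pr3SiCl, imidazole, DMAP (cat.), DMF, 40 °C
Reagents that add atoms: chlorotri(propan-2-yl)silane, CC(C)[Si](Cl)(C(C)C)C(C)C
Why: Imidazole-promoted O-silylation protects both phenols as bulky silyl ethers that tolerate organoaluminium, Grignard, organolithium and alkaline peroxide conditions and are later removed by fluoride.

Step 5
Reactants: 9 2,5-bis(TIPS-oxy)benzaldehyde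
Product: 10 [2,5-bis(TIPS-oxy)phenyl]methanol
Conditions: NaBH4, THF/EtOH, 0 °C
Reagents that add atoms: none
Why: Borohydride reduction of the aldehyde is chemoselective, and the bulky silyl groups suppress oxygen-to-oxygen silyl migration.

Step 6
Reactants: 10 [2,5-bis(TIPS-oxy)phenyl]methanol
Product: 11 2,5-bis(TIPS-oxy)benzyl chloride
Conditions: PPh3, N-chlorosuccinimide, CH2Cl2, 0 °C → rt
Reagents that add atoms: N-chlorosuccinimide, ClN1C(=O)CCC1=O
Why: Appel-type chlorination through the alkoxyphosphonium salt converts the electron-rich benzylic alcohol into the chloride under neutral conditions that do not cleave the silyl ethers.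

Step 7
Reactants: 12 5-chloropent-1-yne; 11 2,5-bis(TIPS-oxy)benzyl chloride
Product: 14 (2E)-1-ArSi-6-chloro-3-methylhex-2-ene, via alkenylalane 13 (not isolated)
Conditions: Me3Al, Cp2ZrCl2 (20 mol%), ClCH2CH2Cl, 0 °C → rt; evaporate; then 11, NiCl2(PPh3)2 (5 mol%) reduced with n-BuLi (10 mol%) to zerovalent nickel, THF, rt
Reagents that add atoms: trimethylaluminium, C[Al](C)C
Why: Zirconium-catalysed syn-carboalumination of the terminal alkyne (Negishi carboalumination) fixes the E trisubstituted alkene, and nickel-catalysed cross-coupling of the alkenylalane with the benzylic chloride forms the aryl–CH2 bond with retention of geometry while the alkyl chloride stays inert.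

Step 8
Reactants: 14 (2E)-1-ArSi-6-chloro-3-methylhex-2-ene
Product: 16 (4E)-6-ArSi-4-methylhex-4-en-1-yl-Bpin, via Grignard reagent 15 (not isolated)
Conditions: Mg, BrCH2CH2Br (cat.), THF, 50 °C; then i-PrO-Bpin, −78 °C → rt
Reagents that add atoms: 4,4,5,5-tetramethyl-2-(propan-2-yloxy)-1,3,2-dioxaborolane, CC(C)OB1OC(C)(C)C(C)(C)O1
Why: Grignard formation at the primary chloride and electrophilic borylation with the alkoxyborate give the primary pinacol boronic ester; aryl silyl ethers and trisubstituted alkenes are inert.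

Step 9
Reactants: 17 ethyl TIB ester; 16 (4E)-6-ArSi-4-methylhex-4-en-1-yl-Bpin
Product: 20 (2S,6E)-8-ArSi-6-methyloct-6-en-2-yl-Bpin (fragment B), via lithiated ethyl ester 18 (not isolated), via boronate complex 19 (not isolated)
Conditions: 17 (1.3 equiv), s-BuLi, (+)-sparteine, Et2O, −78 °C, 5 h; then 16, −78 °C, 1 h; then 35 °C, 16 h
Reagents that add atoms: none
Why: Lithiation–borylation: (+)-sparteine-directed removal of the pro-R hydrogen gives the configurationally stable (R)-α-lithio ester, which is borylated with retention and undergoes 1,2-metallate rearrangement with inversion at the carbenoid carbon, setting the methyl-bearing stereocentre as S.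

Step 10
Reactants: 7 2-Dec-ethyl TIB ester (fragment A); 20 (2S,6E)-8-ArSi-6-methyloct-6-en-2-yl-Bpin (fragment B)
Product: 23 (2S,3S,7E)-9-ArSi-1-Dec-3,7-dimethylnon-7-en-2-yl-Bpin, via lithiated ester 21 (not isolated), via boronate complex 22 (not isolated)
Conditions: 7 (1.3 equiv), s-BuLi (1.25 equiv), (+)-sparteine, Et2O, −78 °C, 5 h; then 20 (1.0 equiv), −78 °C, 2 h; then CHCl3, 60 °C, 16 h
Reagents that add atoms: none
Why: Lithiation–borylation fragment union: reagent-controlled (+)-sparteine deprotonation next to the benzoate oxygen gives the (R)-α-lithio ester, borylation occurs with retention, and 1,2-migration of the secondary alkyl group (retention in the migrating carbon, inversion at the carbenoid carbon) forms the C2–C3 bond, sets C2 as S and carries C3 over as S.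

Step 11
Reactants: 23 (2S,3S,7E)-9-ArSi-1-Dec-3,7-dimethylnon-7-en-2-yl-Bpin
Product: 24 (2S,3S,7E)-9-ArSi-1-Dec-3,7-dimethylnon-7-en-2-ol
Conditions: H2O2 (30%), NaOH (2 M), THF, 0 °C → rt
Reagents that add atoms: hydrogen peroxide, OO
Why: Alkaline peroxide oxidation of the C–B bond (boron-to-oxygen 1,2-shift) proceeds with retention, so the carbinol is 2S, and the electron-rich alkenes and aryl TIPS ethers survive the short cold basic treatment.

Step 12
Reactants: 24 (2S,3S,7E)-9-ArSi-1-Dec-3,7-dimethylnon-7-en-2-ol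
Product: 25 pyridinium (2S,3S,7E)-9-ArSi-1-Dec-3,7-dimethylnon-7-en-2-yl sulfate
Conditions: SO3·pyridine (5 equiv), pyridine, 40 °C
Reagents that add atoms: sulfur trioxide–pyridine complex, [O-]S(=O)(=O)[n+]1ccccc1
Why: O-sulfation of the only free hydroxyl with the SO3–amine complex touches only the O–H bond, so the configuration is kept, and the masked phenols cannot compete.

Step 13
Reactants: 25 pyridinium (2S,3S,7E)-9-ArSi-1-Dec-3,7-dimethylnon-7-en-2-yl sulfate
Product: 26 (2S,3S,7E)-9-(2,5-dihydroxyphenyl)-1-Dec-3,7-dimethylnon-7-en-2-yl hydrogen sulfate (target)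
Conditions: Bu4NF, AcOH, THF, 0 °C, argon; then Dowex 50W (H+ form), MeOH, 0 °C; freeze-dry
Reagents that add atoms: none
Why: Acetic-acid-buffered fluoride desilylation cleaves both aryl silyl ethers without affecting the alkyl sulfate, alkenes or stereocentres, and cation exchange gives the hydrogen sulfate.

**Compound list**
1 | 2,4,6-tri(propan-2-yl)benzoic acid | OC(=O)c1c(C(C)C)cc(C(C)C)cc1C(C)C | starting material
2 | methyl 2,4,6-tri(propan-2-yl)benzoate | COC(=O)c1c(C(C)C)cc(C(C)C)cc1C(C)C | intermediate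
3 | (2E,6E)-1-bromo-3,7,11-trimethyldodeca-2,6,10-triene | CC(C)=CCC/C(C)=C/CC/C(C)=C/CBr | starting material
4 | lithiomethyl 2,4,6-tri(propan-2-yl)benzoate | [Li]COC(=O)c1c(C(C)C)cc(C(C)C)cc1C(C)C | intermediate
5 | (3E,7E)-4,8,12-trimethyltrideca-3,7,11-trien-1-yl 2,4,6-tri(propan-2-yl)benzoate | CC(C)=CCC/C(C)=C/CC/C(C)=C/CCOC(=O)c1c(C(C)C)cc(C(C)C)cc1C(C)C | intermediate
6 | (3E)-4-methyl-6-[(1R)-2,6,6-trimethylcyclohex-2-en-1-yl]hex-3-en-1-yl 2,4,6-tri(propan-2-yl)benzoate (principal component of the partly cyclised mixture) | CC1=CCCC(C)(C)[C@H]1CC/C(C)=C/CCOC(=O)c1c(C(C)C)cc(C(C)C)cc1C(C)C | intermediate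
7 | 2-[(1R,4aR,8aR)-2,5,5,8a-tetramethyl-1,4,4a,5,6,7,8,8a-octahydronaphthalen-1-yl]ethyl 2,4,6-tri(propan-2-yl)benzoate | CC1=CC[C@@H]2C(C)(C)CCC[C@@]2(C)[C@@H]1CCOC(=O)c1c(C(C)C)cc(C(C)C)cc1C(C)C | intermediate
8 | 2,5-dihydroxybenzaldehyde | O=Cc1cc(O)ccc1O | starting material
9 | 2,5-bis{[tri(propan-2-yl)silyl]oxy}benzaldehyde | O=Cc1cc(O[Si](C(C)C)(C(C)C)C(C)C)ccc1O[Si](C(C)C)(C(C)C)C(C)C | intermediate
10 | (2,5-bis{[tri(propan-2-yl)silyl]oxy}phenyl)methanol | OCc1cc(O[Si](C(C)C)(C(C)C)C(C)C)ccc1O[Si](C(C)C)(C(C)C)C(C)C | intermediate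
11 | {[2-(chloromethyl)-1,4-phenylene]bis(oxy)}bis[tri(propan-2-yl)silane] | ClCc1cc(O[Si](C(C)C)(C(C)C)C(C)C)ccc1O[Si](C(C)C)(C(C)C)C(C)C | intermediate
12 | 5-chloropent-1-yne | C#CCCCCl | starting material
13 | [(1E)-5-chloro-2-methylpent-1-en-1-yl]dimethylalumane | ClCCC/C(C)=C/[Al](C)C | intermediate
14 | ({2-[(2E)-6-chloro-3-methylhex-2-en-1-yl]-1,4-phenylene}bis(oxy))bis[tri(propan-2-yl)silane] | ClCCC/C(C)=C/Cc1cc(O[Si](C(C)C)(C(C)C)C(C)C)ccc1O[Si](C(C)C)(C(C)C)C(C)C | intermediate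
15 | chlorido[(4E)-6-(2,5-bis{[tri(propan-2-yl)silyl]oxy}phenyl)-4-methylhex-4-en-1-yl]magnesium | Cl[Mg]CCC/C(C)=C/Cc1cc(O[Si](C(C)C)(C(C)C)C(C)C)ccc1O[Si](C(C)C)(C(C)C)C(C)C | intermediate
16 | 2-[(4E)-6-(2,5-bis{[tri(propan-2-yl)silyl]oxy}phenyl)-4-methylhex-4-en-1-yl]-4,4,5,5-tetramethyl-1,3,2-dioxaborolane | CC1(C)OB(CCC/C(C)=C/Cc2cc(O[Si](C(C)C)(C(C)C)C(C)C)ccc2O[Si](C(C)C)(C(C)C)C(C)C)OC1(C)C | intermediate
17 | ethyl 2,4,6-tri(propan-2-yl)benzoate | CCOC(=O)c1c(C(C)C)cc(C(C)C)cc1C(C)C | starting material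
18 | (1R)-1-lithioethyl 2,4,6-tri(propan-2-yl)benzoate | C[C@@H]([Li])OC(=O)c1c(C(C)C)cc(C(C)C)cc1C(C)C | intermediate
19 | lithium [(4E)-6-(2,5-bis{[tri(propan-2-yl)silyl]oxy}phenyl)-4-methylhex-4-en-1-yl][(1R)-1-{[2,4,6-tri(propan-2-yl)benzoyl]oxy}ethyl](2,3-dimethylbutane-2,3-diolato)borate | [Li+].C[C@H](OC(=O)c1c(C(C)C)cc(C(C)C)cc1C(C)C)[B-]1(CCC/C(C)=C/Cc2cc(O[Si](C(C)C)(C(C)C)C(C)C)ccc2O[Si](C(C)C)(C(C)C)C(C)C)OC(C)(C)C(C)(C)O1 | intermediate
20 | 2-[(2S,6E)-8-(2,5-bis{[tri(propan-2-yl)silyl]oxy}phenyl)-6-methyloct-6-en-2-yl]-4,4,5,5-tetramethyl-1,3,2-dioxaborolane | CC1(C)OB([C@@H](C)CCC/C(C)=C/Cc2cc(O[Si](C(C)C)(C(C)C)C(C)C)ccc2O[Si](C(C)C)(C(C)C)C(C)C)OC1(C)C | intermediate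
21 | (1R)-1-lithio-2-[(1R,4aR,8aR)-2,5,5,8a-tetramethyl-1,4,4a,5,6,7,8,8a-octahydronaphthalen-1-yl]ethyl 2,4,6-tri(propan-2-yl)benzoate | CC1=CC[C@@H]2C(C)(C)CCC[C@@]2(C)[C@@H]1C[C@@H]([Li])OC(=O)c1c(C(C)C)cc(C(C)C)cc1C(C)C | intermediate
22 | lithium [(2S,6E)-8-(2,5-bis{[tri(propan-2-yl)silyl]oxy}phenyl)-6-methyloct-6-en-2-yl][(1R)-2-[(1R,4aR,8aR)-2,5,5,8a-tetramethyl-1,4,4a,5,6,7,8,8a-octahydronaphthalen-1-yl]-1-{[2,4,6-tri(propan-2-yl)benzoyl]oxy}ethyl](2,3-dimethylbutane-2,3-diolato)borate | [Li+].CC1=CC[C@@H]2C(C)(C)CCC[C@@]2(C)[C@@H]1C[C@@H]([B-]1([C@@H](C)CCC/C(C)=C/Cc2cc(O[Si](C(C)C)(C(C)C)C(C)C)ccc2O[Si](C(C)C)(C(C)C)C(C)C)OC(C)(C)C(C)(C)O1)OC(=O)c1c(C(C)C)cc(C(C)C)cc1C(C)C | intermediate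
23 | 2-[(2S,3S,7E)-9-(2,5-bis{[tri(propan-2-yl)silyl]oxy}phenyl)-3,7-dimethyl-1-[(1R,4aR,8aR)-2,5,5,8a-tetramethyl-1,4,4a,5,6,7,8,8a-octahydronaphthalen-1-yl]non-7-en-2-yl]-4,4,5,5-tetramethyl-1,3,2-dioxaborolane | CC1=CC[C@@H]2C(C)(C)CCC[C@@]2(C)[C@@H]1C[C@H](B1OC(C)(C)C(C)(C)O1)[C@@H](C)CCC/C(C)=C/Cc1cc(O[Si](C(C)C)(C(C)C)C(C)C)ccc1O[Si](C(C)C)(C(C)C)C(C)C | intermediate
24 | (2S,3S,7E)-9-(2,5-bis{[tri(propan-2-yl)silyl]oxy}phenyl)-3,7-dimethyl-1-[(1R,4aR,8aR)-2,5,5,8a-tetramethyl-1,4,4a,5,6,7,8,8a-octahydronaphthalen-1-yl]non-7-en-2-ol | CC1=CC[C@@H]2C(C)(C)CCC[C@@]2(C)[C@@H]1C[C@H](O)[C@@H](C)CCC/C(C)=C/Cc1cc(O[Si](C(C)C)(C(C)C)C(C)C)ccc1O[Si](C(C)C)(C(C)C)C(C)C | intermediate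
25 | pyridinium (2S,3S,7E)-9-(2,5-bis{[tri(propan-2-yl)silyl]oxy}phenyl)-3,7-dimethyl-1-[(1R,4aR,8aR)-2,5,5,8a-tetramethyl-1,4,4a,5,6,7,8,8a-octahydronaphthalen-1-yl]non-7-en-2-yl sulfate | CC1=CC[C@@H]2C(C)(C)CCC[C@@]2(C)[C@@H]1C[C@H](OS(=O)(=O)[O-])[C@@H](C)CCC/C(C)=C/Cc1cc(O[Si](C(C)C)(C(C)C)C(C)C)ccc1O[Si](C(C)C)(C(C)C)C(C)C.c1cc[nH+]cc1 | intermediate
26 | (2S,3S,7E)-9-(2,5-dihydroxyphenyl)-3,7-dimethyl-1-[(1R,4aR,8aR)-2,5,5,8a-tetramethyl-1,4,4a,5,6,7,8,8a-octahydronaphthalen-1-yl]non-7-en-2-yl hydrogen sulfate | CC1=CC[C@@H]2C(C)(C)CCC[C@@]2(C)[C@@H]1C[C@H](OS(=O)(=O)O)[C@@H](C)CCC/C(C)=C/Cc1cc(O)ccc1O | target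

**Totals**
Total step count: 13.
Longest linear sequence: 10 steps (steps 4 to 13, from 8 to 26); the fragment A branch is 7 steps (1, 2, 3, 10 to 13).

**Three steps most likely to fail**

Step 3 (enantioselective bicyclisation). The enantiomer ratio and the ring-alkene position are unproven for a benzoate terminus. A moderate ratio is tolerable, because the minor enantiomer becomes a separable diastereomer after step 10. Fallback, setting out from 5 and coming back at 7: cyclise 5 with FSO3H alone (i-PrNO2, −78 °C), the established superacid bicyclisation that gives the same ring-alkene isomer as a racemate, that is 7 together with 2-[(1S,4aS,8aS)-2,5,5,8a-tetramethyl-1,4,4a,5,6,7,8,8a-octahydronaphthalen-1-yl]ethyl 2,4,6-tri(propan-2-yl)benzoate F1. Resolve the racemate by preparative chromatography on a chiral stationary phase (the benzoate is a convenient chromophore). Stereocontrol thus moves from asymmetric catalysis to resolution.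

Step 10 (lithiation–borylation union). Lithiation of the chiral ester may be slow or mismatched, and boronate formation or migration with the α-branched boronic ester may stall. Fallback, setting out from 7 and coming back at 24, replacing the boronate rearrangement by carbonyl addition and metathesis:
- LiAlH4 (THF, reflux) cleaves the hindered ester to 2-[(1R,4aR,8aR)-2,5,5,8a-tetramethyl-1,4,4a,5,6,7,8,8a-octahydronaphthalen-1-yl]ethan-1-ol F2.
- Dess–Martin periodinane gives [(1R,4aR,8aR)-2,5,5,8a-tetramethyl-1,4,4a,5,6,7,8,8a-octahydronaphthalen-1-yl]acetaldehyde F3.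
- Brown syn-crotylboration with (Z)-but-2-enyl-B(Ipc)2 (Ipc antipode chosen for the 2S,3S adduct, −78 °C, then NaOH/H2O2) gives (2S,3S)-3-methyl-1-[(1R,4aR,8aR)-2,5,5,8a-tetramethyl-1,4,4a,5,6,7,8,8a-octahydronaphthalen-1-yl]pent-4-en-2-ol F4.
- In parallel, pent-1-en-4-yne is carboaluminated (Me3Al, Cp2ZrCl2) to dimethyl[(1E)-2-methylpenta-1,4-dien-1-yl]alumane F5, which is coupled with 11 under the nickel conditions of step 7 to give ({2-[(2E)-3-methylhexa-2,5-dien-1-yl]-1,4-phenylene}bis(oxy))bis[tri(propan-2-yl)silane] F6.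
- Cross-metathesis of F4 with excess F6 (second-generation Hoveyda–Grubbs catalyst, RuCl2(H2IMes)(=CH-C6H4-2-O-i-Pr), CH2Cl2, 40 °C) gives (2S,3S,4E,7E)-9-(2,5-bis{[tri(propan-2-yl)silyl]oxy}phenyl)-3,7-dimethyl-1-[(1R,4aR,8aR)-2,5,5,8a-tetramethyl-1,4,4a,5,6,7,8,8a-octahydronaphthalen-1-yl]nona-4,7-dien-2-ol F7.
- Diimide (2-nitrobenzenesulfonohydrazide, Et3N) saturates only the disubstituted alkene and delivers 24.

Step 13 (desilylation and isolation as the hydrogen sulfate). The free hydroquinone is air-sensitive and the sulfate may not tolerate the deprotection and proton exchange. Fallback, setting out from 24 and coming back at 26, using the quinone as the protecting group for the hydroquinone: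
- Bu4NF (THF, 0 °C) removes both silyl groups to give (2S,3S,7E)-9-(2,5-dihydroxyphenyl)-3,7-dimethyl-1-[(1R,4aR,8aR)-2,5,5,8a-tetramethyl-1,4,4a,5,6,7,8,8a-octahydronaphthalen-1-yl]non-7-en-2-ol F8.
- Ag2O (Et2O, rt) oxidises it to 2-[(2E,7S,8S)-8-hydroxy-3,7-dimethyl-9-[(1R,4aR,8aR)-2,5,5,8a-tetramethyl-1,4,4a,5,6,7,8,8a-octahydronaphthalen-1-yl]non-2-en-1-yl]cyclohexa-2,5-diene-1,4-dione F9.
- SO3·NMe3 (DMF, 40 °C) sulfates the only hydroxyl to give trimethylammonium (2S,3S,7E)-9-(3,6-dioxocyclohexa-1,4-dien-1-yl)-3,7-dimethyl-1-[(1R,4aR,8aR)-2,5,5,8a-tetramethyl-1,4,4a,5,6,7,8,8a-octahydronaphthalen-1-yl]non-7-en-2-yl sulfate F10.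
- Na2S2O4 (water/EtOAc, pH 7) reduces the quinone to the hydroquinone, and cation exchange (H+ form) gives 26.

Further compounds
F1 | step 3 | 2-[(1S,4aS,8aS)-2,5,5,8a-tetramethyl-1,4,4a,5,6,7,8,8a-octahydronaphthalen-1-yl]ethyl 2,4,6-tri(propan-2-yl)benzoate | CC1=CC[C@H]2C(C)(C)CCC[C@]2(C)[C@H]1CCOC(=O)c1c(C(C)C)cc(C(C)C)cc1C(C)C
F2 | step 10 | 2-[(1R,4aR,8aR)-2,5,5,8a-tetramethyl-1,4,4a,5,6,7,8,8a-octahydronaphthalen-1-yl]ethan-1-ol | CC1=CC[C@@H]2C(C)(C)CCC[C@@]2(C)[C@@H]1CCO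
F3 | step 10 | [(1R,4aR,8aR)-2,5,5,8a-tetramethyl-1,4,4a,5,6,7,8,8a-octahydronaphthalen-1-yl]acetaldehyde | CC1=CC[C@@H]2C(C)(C)CCC[C@@]2(C)[C@@H]1CC=O
F4 | step 10 | (2S,3S)-3-methyl-1-[(1R,4aR,8aR)-2,5,5,8a-tetramethyl-1,4,4a,5,6,7,8,8a-octahydronaphthalen-1-yl]pent-4-en-2-ol | CC1=CC[C@@H]2C(C)(C)CCC[C@@]2(C)[C@@H]1C[C@H](O)[C@@H](C)C=C
F5 | step 10 | dimethyl[(1E)-2-methylpenta-1,4-dien-1-yl]alumane | C=CC/C(C)=C/[Al](C)C
F6 | step 10 | ({2-[(2E)-3-methylhexa-2,5-dien-1-yl]-1,4-phenylene}bis(oxy))bis[tri(propan-2-yl)silane] | C=CC/C(C)=C/Cc1cc(O[Si](C(C)C)(C(C)C)C(C)C)ccc1O[Si](C(C)C)(C(C)C)C(C)C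
F7 | step 10 | (2S,3S,4E,7E)-9-(2,5-bis{[tri(propan-2-yl)silyl]oxy}phenyl)-3,7-dimethyl-1-[(1R,4aR,8aR)-2,5,5,8a-tetramethyl-1,4,4a,5,6,7,8,8a-octahydronaphthalen-1-yl]nona-4,7-dien-2-ol | CC1=CC[C@@H]2C(C)(C)CCC[C@@]2(C)[C@@H]1C[C@H](O)[C@@H](C)/C=C/C/C(C)=C/Cc1cc(O[Si](C(C)C)(C(C)C)C(C)C)ccc1O[Si](C(C)C)(C(C)C)C(C)C
F8 | step 13 | (2S,3S,7E)-9-(2,5-dihydroxyphenyl)-3,7-dimethyl-1-[(1R,4aR,8aR)-2,5,5,8a-tetramethyl-1,4,4a,5,6,7,8,8a-octahydronaphthalen-1-yl]non-7-en-2-ol | CC1=CC[C@@H]2C(C)(C)CCC[C@@]2(C)[C@@H]1C[C@H](O)[C@@H](C)CCC/C(C)=C/Cc1cc(O)ccc1O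
F9 | step 13 | 2-[(2E,7S,8S)-8-hydroxy-3,7-dimethyl-9-[(1R,4aR,8aR)-2,5,5,8a-tetramethyl-1,4,4a,5,6,7,8,8a-octahydronaphthalen-1-yl]non-2-en-1-yl]cyclohexa-2,5-diene-1,4-dione | CC1=CC[C@@H]2C(C)(C)CCC[C@@]2(C)[C@@H]1C[C@H](O)[C@@H](C)CCC/C(C)=C/CC1=CC(=O)C=CC1=O
F10 | step 13 | trimethylammonium (2S,3S,7E)-9-(3,6-dioxocyclohexa-1,4-dien-1-yl)-3,7-dimethyl-1-[(1R,4aR,8aR)-2,5,5,8a-tetramethyl-1,4,4a,5,6,7,8,8a-octahydronaphthalen-1-yl]non-7-en-2-yl sulfate | CC1=CC[C@@H]2C(C)(C)CCC[C@@]2(C)[C@@H]1C[C@H](OS(=O)(=O)[O-])[C@@H](C)CCC/C(C)=C/CC1=CC(=O)C=CC1=O.C[NH+](C)C
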